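At early times the dawn flask already shows 48.9 % of its substrate charge as target at 12.0 s, while the summer flask shows 5.0 %. We want the target in five new flasks after 2.0 min.

common to all: initiator 2.5 mM

| charge | substrate | reagent | remark | time |
|---|---|---|---|---|
| dawn | 0.0036 M | 0.050 M | run made earlier |  |
| summer | 0.042 M | 0.050 M | run made earlier |  |
| blue | 0.0030 M | 0.0500 M |  | 2.0 min |
| green | 0.0060 M | 0.0500 M |  | 2.0 min |
| grey | 0.012 M | 0.0500 M |  | 2.0 min |
| ochre | 0.025 M | 0.0500 M |  | 2.0 min |
| violet | 0.050 M | 0.0500 M |  | 2.0 min |

| dawn: time / s | dawn: target / % | summer: time / s | summer: target / % |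
|---|---|---|---|
| 12.0 | 48.9 | 12.0 | 5.0 |
| 25.0 | 67.7 | 25.0 | 7.8 |
| 40.0 | 67.3 | 40.0 | 10.5 |
| 50.0 | 66.7 | 50.0 | 12.8 |
| 60.0 | 66.7 | 60.0 | 13.8 |

(scatter of a reading: 0.5 percentage points)

* [target] at the end for blue, green, grey, ochre, violet, in this order
* how that number moves from the first to the last of them (hardly changes / rises all the way / falls all the way / falls, then rises / rises, then falls)

- "hardly changes" means that all values lie within two and a half points (for a concentration: within two and a half percent of the largest)

Dawn stands level from 25.0 s on, so we average its level readings into the plateau share, the fraction of the substrate charge that is target once a flask has stopped: 67.1 %. At the low end we reckon the target as the share of the charge, which for blue is 0.00201 M. At the high end, summer has reached 13.8 % at 60.0 s, well below the share, and it is still climbing slowly. To join the two ends, we ask what charge has a share equal to summer's target at that reading. The answer is 0.00864 M, and since summer's readings are still rising at 60.0 s, we take this as our estimate, on the low side, of where the row turns.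

The forecast gives 0.002 M, 0.004 M, 0.0079 M, 0.0098 M and 0.008 M, so its shape is rises, then falls, on the ground that “the cap shrinks as substrate rises”.

The flasks give 0.00200 M, 0.00398 M, 0.00781 M, 0.00794 M and 0.00677 M, and the shape is rises, then falls.

    initiator → 2 initiating radical (k = 0.0170 /s)
    substrate + initiating radical → capped initiator + first chain carrier (k = 1.80 × 10⁵ /M/s)
    reagent + first chain carrier → target + second chain carrier (k = 1400 /M/s)
    substrate + second chain carrier → released group + first chain carrier (k = 5400 /M/s)
    first chain carrier → ended carrier (k = 26.0 /s)
    2 first chain carrier → ended chains (k = 2.00 × 10⁶ /M/s)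
    substrate + target → side product (k = 0.0860 /M/s)

Forecast and flask part further at ochre than at violet, with 0.0098 M against 0.00794 M. Grey ends with 0 % of its substrate left and 65.1 % of its charge as target, against the share of 67.1 %. Ochre ends with 44.4 % of its substrate left and 31.8 % of its charge as target, while the share applied to the part consumed gives 37.3 %. The row turns at 0.014 M, above our estimate of 0.00864 M.

The data are calculated from invented constants; the scatter is artificial.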